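**Retrosynthetic overview**
- The pyran ring is closed last: the tertiary hydroxyl of an (E)-3-alkenyl-2-methoxy-5-methylbenzoquinone adds to the methoxy-bearing quinone carbon after a light-driven E→Z isomerisation, so the C-2 stereocenter is the untouched carbinol of (R)-linalool.
- That quinone comes from a Heck union of an iodo-trimethoxytoluene with the vinyl group of the complete side-chain lactone, followed by oxidative demethylation.
- The side-chain lactone comes from a Z-selective Still–Gennari olefination (aldehyde + α-alkylated phosphonoacetate), then ketal hydrolysis and lactonisation.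
- The aldehyde comes from (R)-linalool (allylic oxidation, bromide, two-carbon homologation); the phosphonate from (R)-α-hydroxy-γ-butyrolactone (MeMgBr, acetonide, iodide, alkylation).
- Ring order: δ-lactone first, pyran ring of the chromenequinone last; the quinone carbocycle is bought as the arene.

Assumption: (R)-(−)-linalool, (R)-α-hydroxy-γ-butyrolactone (made on scale from D-malic acid), methyl bis(2,2,2-trifluoroethyl)phosphonoacetate and 1,2,4-trimethoxy-5-methylbenzene are bought, and the optical purity of the target is that of the two chiral purchases.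

**Route**

Step 1
Reactants: 1 (3R)-3,7-dimethylocta-1,6-dien-3-ol ((R)-linalool)
Product: 2 (2E,6R)-2,6-dimethylocta-2,7-diene-1,6-diol
Conditions: SeO2 (0.3 equiv), t-BuOOH (2.5 equiv), CH2Cl2, 25 °C
Reagents that add atoms: tert-butyl hydroperoxide, CC(C)(C)OO (oxygen atom, carried by catalytic SeO2, O=[Se]=O)
Why: SeO2-catalysed allylic oxidation (ene reaction then [2,3]-sigmatropic shift) oxidises only the (E)-methyl of the trisubstituted alkene, the vinyl group having no allylic hydrogen, and the carbinol stereocenter is not involved.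

Step 2
Reactants: 2 (2E,6R)-2,6-dimethylocta-2,7-diene-1,6-diol
Product: 3 (3R,6E)-8-bromo-3,7-dimethylocta-1,6-dien-3-ol
Conditions: CBr4 (1.1 equiv), PPh3 (1.1 equiv), CH2Cl2, −20 °C
Reagents that add atoms: carbon tetrabromide, BrC(Br)(Br)Br
Why: Appel bromination activates only the unhindered primary allylic hydroxyl at low temperature, the tertiary carbinol being too hindered to form the alkoxyphosphonium ion.

Step 3
Reactants: 3 (3R,6E)-8-bromo-3,7-dimethylocta-1,6-dien-3-ol
Product: 5 (4E,8R)-8-hydroxy-4,8-dimethyldeca-4,9-dienal, via N-cyclohexyl imine 4 (not isolated)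
Conditions: N-cyclohexylethanimine (2.5 equiv), LiN(iPr)2 (2.5 equiv), THF, −78 °C, add 3, −78 to −20 °C; then AcOH/NaOAc buffer (pH 4.5), 25 °C
Reagents that add atoms: N-cyclohexylethanimine, CC=NC1CCCCC1; water, O
Why: Stork metalloenamine alkylation, in which the lithiated imine displaces the primary allylic bromide by SN2 at −78 °C faster than the tertiary alkoxide can cyclise, and buffered hydrolysis releases the aldehyde without ionising the allylic alcohol.

Step 4
Reactants: 6 (3R)-3-hydroxyoxolan-2-one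
Product: 7 (3R)-2-methylpentane-2,3,5-triol
Conditions: MeMgBr (3.5 equiv), THF, 0 to 25 °C; aq. NH4Cl
Reagents that add atoms: methylmagnesium bromide, C[Mg]Br
Why: Double Grignard addition to the lactone carbonyl gives the tertiary carbinol, and the α-alkoxide formed first blocks enolisation so the (R) centre bought in 6 is retained.

Step 5
Reactants: 7 (3R)-2-methylpentane-2,3,5-triol
Product: 8 2-[(4R)-2,2,5,5-tetramethyl-1,3-dioxolan-4-yl]ethan-1-ol
Conditions: 2,2-dimethoxypropane (3 equiv), TsOH·H2O (5 mol%), acetone, 25 °C, 12 h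
Reagents that add atoms: 2,2-dimethoxypropane, COC(C)(C)OC
Why: Thermodynamic acetalisation, in which the five-membered dioxolane on the secondary/tertiary 1,2-diol (gem-dialkyl effect) is favoured over the six-membered 1,3-dioxane and the primary hydroxyl stays free.

Step 6
Reactants: 8 2-[(4R)-2,2,5,5-tetramethyl-1,3-dioxolan-4-yl]ethan-1-ol
Product: 9 (4R)-4-(2-iodoethyl)-2,2,5,5-tetramethyl-1,3-dioxolane
Conditions: I2 (1.2 equiv), PPh3 (1.2 equiv), imidazole (1.5 equiv), CH2Cl2, 0 to 25 °C
Reagents that add atoms: iodine, II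
Why: Appel-type iodination (Garegg–Samuelsson conditions) converts the primary alcohol to the iodide without touching the ketal or the stereocenter.

Step 7
Reactants: 9 (4R)-4-(2-iodoethyl)-2,2,5,5-tetramethyl-1,3-dioxolane; 10 methyl 2-[bis(2,2,2-trifluoroethoxy)phosphoryl]acetate
Product: 11 methyl 2-[bis(2,2,2-trifluoroethoxy)phosphoryl]-4-[(4R)-2,2,5,5-tetramethyl-1,3-dioxolan-4-yl]butanoate
Conditions: 10 (1.5 equiv), NaH (1.4 equiv), DMF, 0 °C; then 9, 50 °C
Reagents that add atoms: none
Why: SN2 C-alkylation of the sodium phosphonoacetate with an unhindered primary iodide, where excess 10 suppresses dialkylation and the new α-centre (both epimers) disappears in step 8.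

Step 8
Reactants: 11 methyl 2-[bis(2,2,2-trifluoroethoxy)phosphoryl]-4-[(4R)-2,2,5,5-tetramethyl-1,3-dioxolan-4-yl]butanoate; 5 (4E,8R)-8-hydroxy-4,8-dimethyldeca-4,9-dienal
Product: 12 methyl (2Z,6E,10R)-10-hydroxy-6,10-dimethyl-2-{2-[(4R)-2,2,5,5-tetramethyl-1,3-dioxolan-4-yl]ethyl}dodeca-2,6,11-trienoate
Conditions: 11, KN(SiMe3)2 (1.0 equiv), 18-crown-6 (4 equiv), THF, −78 °C; then 5, −78 °C
Reagents that add atoms: none
Why: Still–Gennari modification of the Horner–Wadsworth–Emmons reaction, in which the electron-poor bis(trifluoroethyl) phosphonate eliminates under kinetic control to give the (Z)-trisubstituted enoate with the ester cis to the new chain, while the stabilised anion does not deprotonate the tertiary alcohol.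

Step 9
Reactants: 12 methyl (2Z,6E,10R)-10-hydroxy-6,10-dimethyl-2-{2-[(4R)-2,2,5,5-tetramethyl-1,3-dioxolan-4-yl]ethyl}dodeca-2,6,11-trienoate
Product: 14 (3Z,6R)-3-[(4E,8R)-8-hydroxy-4,8-dimethyldeca-4,9-dien-1-ylidene]-6-(2-hydroxypropan-2-yl)oxan-2-one, via dihydroxy ester 13 (not isolated)
Conditions: AcOH/H2O (4:1), 40 °C; then PPTS (0.1 equiv), toluene, 60 °C
Reagents that add atoms: none
Why: Acid hydrolysis of the isopropylidene ketal followed by acid-catalysed lactonisation of the δ-hydroxy ester through the secondary hydroxyl (six-membered ring favoured over the seven-membered alternative), with no bond to either stereocenter broken and the (Z)-alkene retained.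

Step 10
Reactants: 15 1,2,4-trimethoxy-5-methylbenzene
Product: 17 3-iodo-1,2,4-trimethoxy-5-methylbenzene, via aryllithium 16 (not isolated)
Conditions: n-BuLi (1.1 equiv), TMEDA (1.1 equiv), THF, 0 °C; then I2 (1.2 equiv), −78 to 25 °C
Reagents that add atoms: iodine, II
Why: Directed ortho-metalation, in which n-BuLi removes the proton flanked by two methoxy groups (C-3) and iodinolysis of the aryllithium gives the iodide regiospecifically.

Step 11
Reactants: 14 (3Z,6R)-3-[(4E,8R)-8-hydroxy-4,8-dimethyldeca-4,9-dien-1-ylidene]-6-(2-hydroxypropan-2-yl)oxan-2-one; 17 3-iodo-1,2,4-trimethoxy-5-methylbenzene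
Product: 18 (3Z,6R)-3-[(4E,8R,9E)-8-hydroxy-4,8-dimethyl-10-(2,3,6-trimethoxy-5-methylphenyl)deca-4,9-dien-1-ylidene]-6-(2-hydroxypropan-2-yl)oxan-2-one
Conditions: Pd(OAc)2 (5 mol%), n-Bu4NCl (1 equiv), NaHCO3 (2.5 equiv), DMF, 85 °C
Reagents that add atoms: none
Why: Mizoroki–Heck reaction under Jeffery conditions, in which the aryl–palladium species adds to the terminal carbon of the only monosubstituted alkene and, with a quaternary carbon on the other side, β-hydride elimination can only give the (E)-styrene, leaving the carbinol centre untouched.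

Step 12
Reactants: 18 (3Z,6R)-3-[(4E,8R,9E)-8-hydroxy-4,8-dimethyl-10-(2,3,6-trimethoxy-5-methylphenyl)deca-4,9-dien-1-ylidene]-6-(2-hydroxypropan-2-yl)oxan-2-one
Product: 19 (3Z,6R)-3-[(4E,8R,9E)-8-hydroxy-10-(2-methoxy-5-methyl-3,6-dioxocyclohexa-1,4-dien-1-yl)-4,8-dimethyldeca-4,9-dien-1-ylidene]-6-(2-hydroxypropan-2-yl)oxan-2-one
Conditions: (NH4)2Ce(NO3)6 (2.5 equiv), pyridine-2,6-dicarboxylic acid N-oxide (2.5 equiv), MeCN/H2O (2:1), 0 °C, 10 min, dark
Reagents that add atoms: water, O
Why: Oxidative demethylation by (NH4)2Ce(NO3)6 converts the para-dimethoxy pair into the 1,4-quinone and leaves the third methoxy group as a vinylogous ester, while the N-oxide ligand keeps the medium near neutral so the tertiary allylic alcohol does not ionise.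

Step 13
Reactants: 19 (3Z,6R)-3-[(4E,8R,9E)-8-hydroxy-10-(2-methoxy-5-methyl-3,6-dioxocyclohexa-1,4-dien-1-yl)-4,8-dimethyldeca-4,9-dien-1-ylidene]-6-(2-hydroxypropan-2-yl)oxan-2-one
Product: 21 (2R)-2,6-dimethyl-2-{(3E)-7-[(3Z,6R)-6-(2-hydroxypropan-2-yl)-2-oxooxan-3-ylidene]-4-methylhept-3-en-1-yl}-2H-chromene-5,8-dione, via (9Z)-alkenylquinone 20 (not isolated)
Conditions: hν (450 nm LEDs), K2CO3 (0.2 equiv), MeCN (2 mM), Ar, 20 °C
Reagents that add atoms: none
Why: Proposed new method: direct visible-light excitation of the push–pull alkenyl-methoxyquinone chromophore gives a twisted excited state that relaxes to a photostationary mixture enriched in the less conjugated, weaker-absorbing (Z)-alkene 20; only in 20 can the tertiary hydroxyl reach the methoxy-bearing quinone carbon, and a thermal 6-endo conjugate addition–elimination (loss of MeOH) drains 20 irreversibly to the pyranoquinone with the C–O bond of the linalool-derived stereocenter never broken, so C-2 is (R) by retention; the closest known reaction types are the photoisomerisation–lactonisation of (E)-o-hydroxycinnamates to coumarins and alkoxy exchange on 2-methoxy-1,4-benzoquinones.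

**Compound list**
1 | (3R)-3,7-dimethylocta-1,6-dien-3-ol, (R)-linalool | C=C[C@@](C)(CCC=C(C)C)O | starting material
2 | (2E,6R)-2,6-dimethylocta-2,7-diene-1,6-diol | C=C[C@@](C)(CC/C=C(\C)CO)O | intermediate
3 | (3R,6E)-8-bromo-3,7-dimethylocta-1,6-dien-3-ol | C=C[C@@](C)(CC/C=C(\C)CBr)O | intermediate
4 | (3R,6E)-10-(cyclohexylimino)-3,7-dimethyldeca-1,6-dien-3-ol | C=C[C@@](C)(CC/C=C(\C)CCC=NC1CCCCC1)O | intermediate
5 | (4E,8R)-8-hydroxy-4,8-dimethyldeca-4,9-dienal | C=C[C@@](C)(CC/C=C(\C)CCC=O)O | intermediate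
6 | (3R)-3-hydroxyoxolan-2-one, (R)-α-hydroxy-γ-butyrolactone | O[C@@H]1CCOC1=O | starting material
7 | (3R)-2-methylpentane-2,3,5-triol | CC(C)(O)[C@H](O)CCO | intermediate
8 | 2-[(4R)-2,2,5,5-tetramethyl-1,3-dioxolan-4-yl]ethan-1-ol | OCC[C@H]1OC(C)(C)OC1(C)C | intermediate
9 | (4R)-4-(2-iodoethyl)-2,2,5,5-tetramethyl-1,3-dioxolane | ICC[C@H]1OC(C)(C)OC1(C)C | intermediate
10 | methyl 2-[bis(2,2,2-trifluoroethoxy)phosphoryl]acetate | COC(=O)CP(=O)(OCC(F)(F)F)OCC(F)(F)F | starting material
11 | methyl 2-[bis(2,2,2-trifluoroethoxy)phosphoryl]-4-[(4R)-2,2,5,5-tetramethyl-1,3-dioxolan-4-yl]butanoate (both C-2 epimers) | COC(=O)C(CC[C@H]1OC(C)(C)OC1(C)C)P(=O)(OCC(F)(F)F)OCC(F)(F)F | intermediate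
12 | methyl (2Z,6E,10R)-10-hydroxy-6,10-dimethyl-2-{2-[(4R)-2,2,5,5-tetramethyl-1,3-dioxolan-4-yl]ethyl}dodeca-2,6,11-trienoate | C=C[C@@](C)(CC/C=C(\C)CC/C=C(/CC[C@H]1OC(C)(C)OC1(C)C)C(=O)OC)O | intermediate
13 | methyl (2Z,6E,10R)-2-[(3R)-3,4-dihydroxy-4-methylpentyl]-10-hydroxy-6,10-dimethyldodeca-2,6,11-trienoate | C=C[C@@](C)(CC/C=C(\C)CC/C=C(/CC[C@@H](O)C(C)(C)O)C(=O)OC)O | intermediate
14 | (3Z,6R)-3-[(4E,8R)-8-hydroxy-4,8-dimethyldeca-4,9-dien-1-ylidene]-6-(2-hydroxypropan-2-yl)oxan-2-one | C=C[C@@](C)(CC/C=C(\C)CC/C=C1/CC[C@H](C(C)(C)O)OC1=O)O | intermediate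
15 | 1,2,4-trimethoxy-5-methylbenzene | COc1cc(C)c(OC)cc1OC | starting material
16 | (2,3,6-trimethoxy-5-methylphenyl)lithium | COc1cc(C)c(OC)c([Li])c1OC | intermediate
17 | 3-iodo-1,2,4-trimethoxy-5-methylbenzene | COc1cc(C)c(OC)c(I)c1OC | intermediate
18 | (3Z,6R)-3-[(4E,8R,9E)-8-hydroxy-4,8-dimethyl-10-(2,3,6-trimethoxy-5-methylphenyl)deca-4,9-dien-1-ylidene]-6-(2-hydroxypropan-2-yl)oxan-2-one | COc1cc(C)c(OC)c(/C=C/[C@@](C)(CC/C=C(\C)CC/C=C2/CC[C@H](C(C)(C)O)OC2=O)O)c1OC | intermediate
19 | (3Z,6R)-3-[(4E,8R,9E)-8-hydroxy-10-(2-methoxy-5-methyl-3,6-dioxocyclohexa-1,4-dien-1-yl)-4,8-dimethyldeca-4,9-dien-1-ylidene]-6-(2-hydroxypropan-2-yl)oxan-2-one | O=C1C(OC)=C(/C=C/[C@@](C)(CC/C=C(\C)CC/C=C2/CC[C@H](C(C)(C)O)OC2=O)O)C(=O)C(C)=C1 | intermediate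
20 | (3Z,6R)-3-[(4E,8R,9Z)-8-hydroxy-10-(2-methoxy-5-methyl-3,6-dioxocyclohexa-1,4-dien-1-yl)-4,8-dimethyldeca-4,9-dien-1-ylidene]-6-(2-hydroxypropan-2-yl)oxan-2-one | O=C1C(OC)=C(/C=C\[C@@](C)(CC/C=C(\C)CC/C=C2/CC[C@H](C(C)(C)O)OC2=O)O)C(=O)C(C)=C1 | intermediate
21 | (2R)-2,6-dimethyl-2-{(3E)-7-[(3Z,6R)-6-(2-hydroxypropan-2-yl)-2-oxooxan-3-ylidene]-4-methylhept-3-en-1-yl}-2H-chromene-5,8-dione | CC1=CC(=O)C2=C(C=C[C@@](C)(CC/C=C(\C)CC/C=C3/CC[C@H](C(C)(C)O)OC3=O)O2)C1=O | target

**Step count**
Total step count: 13.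
Longest linear sequence: 9 steps (6 to 21 through steps 4, 5, 6, 7, 8, 9, 11, 12, 13).

**Steps most likely to fail**

Step 13 (the proposed new step). The photostationary mixture may not drain cleanly. The excited quinone may attack the remote trisubstituted alkenes. The product 2H-chromene may also ring-open photochemically and lose optical purity at C-2. The fallback uses known chemistry and keeps light away from any quinone. It sets out from 18: triplet-sensitised E→Z isomerisation of the electron-rich styrene (Ir[dF(CF3)ppy]2(dtbbpy)PF6 1 mol%, 450 nm, MeCN) gives (3Z,6R)-3-[(4E,8R,9Z)-8-hydroxy-4,8-dimethyl-10-(2,3,6-trimethoxy-5-methylphenyl)deca-4,9-dien-1-ylidene]-6-(2-hydroxypropan-2-yl)oxan-2-one F1. Oxidative demethylation of F1 under the conditions of step 12 then comes back to the route at 20, which closes in the dark (K2CO3, MeCN) to 21.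

Step 12. The electron-rich styrenyl tertiary allylic alcohol can ionise under the acidity of the cerium oxidant, and the alkenylquinone is prone to dimerisation. The fallback replaces the chemical oxidant by a base-buffered electrochemical one. It sets out from 18: constant-current anodic oxidation in methanol (1% KOH, graphite anode, Pt cathode, undivided cell, 0 °C) gives the quinone bis(dimethyl ketal) (3Z,6R)-3-[(4E,8R,9E)-8-hydroxy-10-(2,3,3,6,6-pentamethoxy-5-methylcyclohexa-1,4-dien-1-yl)-4,8-dimethyldeca-4,9-dien-1-ylidene]-6-(2-hydroxypropan-2-yl)oxan-2-one F2. Hydrolysis of F2 with 1% aqueous AcOH in acetone at 0 °C comes back to the route at 19.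

Step 9. The acid needed to open the hindered ketal may also ionise the linalool-type tertiary allylic alcohol (allyl cation, cyclisation onto the neighbouring alkene). The fallback moves the acid step ahead of the fragment union. It sets out from 11: TsOH in MeOH, then toluene at 60 °C, removes the ketal and lactonises to (6R)-3-[bis(2,2,2-trifluoroethoxy)phosphoryl]-6-(2-hydroxypropan-2-yl)oxan-2-one F3. Olefination of F3 with 5 (KN(SiMe3)2 2 equiv, 18-crown-6, THF, −78 °C) comes back to the route at 14 with no acid used after the allylic alcohol is on board. The Z/E ratio of this cyclic reagent has to be measured and the E isomer removed by chromatography.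

**Further compounds**
F1 | step 13 | (3Z,6R)-3-[(4E,8R,9Z)-8-hydroxy-4,8-dimethyl-10-(2,3,6-trimethoxy-5-methylphenyl)deca-4,9-dien-1-ylidene]-6-(2-hydroxypropan-2-yl)oxan-2-one | COc1cc(C)c(OC)c(/C=C\[C@@](C)(CC/C=C(\C)CC/C=C2/CC[C@H](C(C)(C)O)OC2=O)O)c1OC
F2 | step 12 | (3Z,6R)-3-[(4E,8R,9E)-8-hydroxy-10-(2,3,3,6,6-pentamethoxy-5-methylcyclohexa-1,4-dien-1-yl)-4,8-dimethyldeca-4,9-dien-1-ylidene]-6-(2-hydroxypropan-2-yl)oxan-2-one | COC1=C(/C=C/[C@@](C)(CC/C=C(\C)CC/C=C2/CC[C@H](C(C)(C)O)OC2=O)O)C(OC)(OC)C(C)=CC1(OC)OC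
F3 | step 9 | (6R)-3-[bis(2,2,2-trifluoroethoxy)phosphoryl]-6-(2-hydroxypropan-2-yl)oxan-2-one | CC(C)(O)[C@H]1CCC(P(=O)(OCC(F)(F)F)OCC(F)(F)F)C(=O)O1
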